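**Retrosynthetic overview**

1. Ring numbering: the 13-membered carbocycle is numbered C1 (CHOAc), C3(Me)=C4, C7(Me)(OH), C8=C9, C10(iPr), C13(Me)(CHO). The strategy rests on C10, an isopropyl-bearing allylic stereocentre next to the E-C8=C9 alkene; it is treated as the γ-carbon of an isopropyl-substituted allyl electrophile that a C9 alkenyl nucleophile attacks.
2. C9–C10 is cut by a chiral NHC–copper-catalysed alkenyl SN2′ coupling of an (E)-alkenyl–B(pin) (C3–C9, from (R)-linalool, which supplies C7) with (E)-4-methylpent-2-enyl diethyl phosphate (C10–C12).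
3. C12–C13 is cut by a Frater–Seebach alkylation: the C12 triflate meets the dianion of ethyl (2S,3S)-3-hydroxy-2-methylhept-5-ynoate, so that C1 sets the quaternary C13.
4. The only ring is closed last, at C3≡C4, by ring-closing alkyne metathesis; hydroxyl-directed trans-hydrostannation and methylation then give E-C3(Me)=C4.
5. End game: ester to aldehyde, acetylation of C1–OH, removal of the C7 silyl ether.

Key step: step 8

Assumption: the antipode of the sulfonate-bearing imidazolinium salt is chosen according to the known sense of induction for E-disubstituted allylic phosphates so that C10 forms as drawn; the sense is assigned by analogy, not verified for this substrate.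

**Route**

Step 1
Reactants: 1 (R)-linalool
Product: 2 triethyl{[(3R)-3,7-dimethylocta-1,6-dien-3-yl]oxy}silane
Conditions: TESOTf, 2,6-lutidine, CH2Cl2, −78 → 0 °C
Reagents that add atoms: triethylsilyl trifluoromethanesulfonate, CC[Si](CC)(CC)OS(=O)(=O)C(F)(F)F
Why: Silyl triflate silylation is the standard way to protect a hindered tertiary allylic alcohol, and the C–O bond at the stereocentre is not touched.

Step 2
Reactants: 2 triethyl{[(3R)-3,7-dimethylocta-1,6-dien-3-yl]oxy}silane
Product: 4 (4R)-4-methyl-4-(triethylsilyloxy)hex-5-enal, via ozonide 3 (not isolated)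
Conditions: O3 (1 equiv, Sudan Red 7B end point), CH2Cl2, −78 °C; then PPh3, −78 °C → rt
Reagents that add atoms: ozone, [O-][O+]=O
Why: In this chemoselective ozonolysis with reductive work-up, the electron-rich trisubstituted alkene should react with ozone much faster than the monosubstituted vinyl group, which sits on the crowded silyloxy-bearing quaternary carbon.

Step 3
Reactants: 4 (4R)-4-methyl-4-(triethylsilyloxy)hex-5-enal
Product: 5 triethyl{[(3R)-3-methylhept-1-en-6-yn-3-yl]oxy}silane
Conditions: dimethyl (1-diazo-2-oxopropyl)phosphonate, K2CO3, MeOH, 0 °C → rt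
Reagents that add atoms: dimethyl (1-diazo-2-oxopropyl)phosphonate, CC(=O)C(=[N+]=[N-])P(=O)(OC)OC
Why: The Ohira–Bestmann alkynylation converts an unhindered aldehyde into the terminal alkyne under mild carbonate conditions that a tertiary triethylsilyl ether should tolerate.

Step 4
Reactants: 5 triethyl{[(3R)-3-methylhept-1-en-6-yn-3-yl]oxy}silane
Product: 7 triethyl{[(3R)-3-methyloct-1-en-6-yn-3-yl]oxy}silane, via lithium acetylide 6 (not isolated)
Conditions: n-BuLi, THF, −78 °C; then MeI, −78 °C → rt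
Reagents that add atoms: iodomethane, CI
Why: Acetylide alkylation with iodomethane caps the alkyne with the methyl group that alkyne metathesis later expels as but-2-yne.

Step 5
Reactants: 7 triethyl{[(3R)-3-methyloct-1-en-6-yn-3-yl]oxy}silane
Product: 9 (2R)-2-methyl-2-(triethylsilyloxy)hept-5-ynal, via trioxolane 8 (not isolated)
Conditions: O3 (1 equiv, Sudan Red 7B end point), CH2Cl2, −78 °C; then PPh3, −78 °C → rt
Reagents that add atoms: ozone, [O-][O+]=O
Why: Ozonolysis with reductive work-up cleaves an alkene far faster than an internal alkyne, and the resulting aldehyde has a quaternary α-carbon and cannot epimerise.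

Step 6
Reactants: 9 (2R)-2-methyl-2-(triethylsilyloxy)hept-5-ynal; 10 2-(dichloromethyl)-4,4,5,5-tetramethyl-1,3,2-dioxaborolane
Product: 11 4,4,5,5-tetramethyl-2-[(1E,3R)-3-methyl-3-(triethylsilyloxy)oct-1-en-6-yn-1-yl]-1,3,2-dioxaborolane
Conditions: CrCl2 (8 equiv), LiI (additive), THF, rt
Reagents that add atoms: none
Why: In this Takai–Utimoto-type boryl-olefination the geminal dichromium reagent formed from 10 adds to the aldehyde and eliminates to the (E)-alkenyl boronate, and the E preference is strongest for hindered aldehydes.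

Step 7
Reactants: 12 (E)-4-methylpent-2-en-1-ol
Product: 13 diethyl (E)-4-methylpent-2-en-1-yl phosphate
Conditions: ClP(O)(OEt)2, Et3N, DMAP (cat.), CH2Cl2, 0 °C → rt
Reagents that add atoms: diethyl chlorophosphate, CCOP(=O)(Cl)OCC
Why: O-Phosphorylation of a primary allylic alcohol gives the leaving group used in copper-catalysed allylic substitution without touching the E-alkene.

Step 8
Reactants: 11 4,4,5,5-tetramethyl-2-[(1E,3R)-3-methyl-3-(triethylsilyloxy)oct-1-en-6-yn-1-yl]-1,3,2-dioxaborolane; 13 diethyl (E)-4-methylpent-2-en-1-yl phosphate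
Product: 14 triethyl{[(3R,4E,6R)-6-methyl-3-(propan-2-yl)undeca-1,4-dien-9-yn-6-yl]oxy}silane
Conditions: CuCl (10 mol%), chiral sulfonate-bearing 4,5-diphenylimidazolinium salt (N-2-sulfonatoaryl, N-2,6-diisopropylphenyl; 11 mol%), NaOMe (2 equiv), 13 (1.5 equiv), THF, 22 → 60 °C
Reagents that add atoms: none
Why: Methoxide turns boronate 11 into a borate from which the (E)-alkenyl group passes with retention to the NHC-bound copper centre (monovalent copper); the alkenylcopper then attacks phosphate 13 in an SN2′ sense at the γ-carbon (C10), with the sulfonate arm and its sodium ion holding the phosphate, and the allylcopper species (trivalent copper) collapses by reductive elimination to the branched 1,4-diene, forming C9–C10. The closest known reaction type is the NHC–copper-catalysed enantioselective allylic substitution of E-disubstituted allylic phosphates by alkenyl–B(pin) reagents. No ring is closed in this step. The one new stereocentre, C10, is set by the chiral sulfonate-bridged NHC ligand, which distinguishes the two faces of the E-alkene of 13; the C7 centre of 11 is remote from the reacting carbon, so the outcome should be catalyst-controlled. The step needs SN2′ over SN2 selectivity, enantiofacial selectivity and retention of alkene geometry: the first two are secured by the chelating sulfonate ligand acting on the E-phosphate, the last by the stereoretentive boron-to-copper transfer. The internal alkyne and the tertiary silyl ether should be inert to methoxide and copper under these conditions.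

Step 9
Reactants: 14 triethyl{[(3R,4E,6R)-6-methyl-3-(propan-2-yl)undeca-1,4-dien-9-yn-6-yl]oxy}silane
Product: 16 (3S,4E,6R)-6-methyl-3-(propan-2-yl)-6-(triethylsilyloxy)undec-4-en-9-yn-1-ol, via alkylborane 15 (not isolated)
Conditions: 9-BBN (1.3 equiv), THF, 0 °C → rt; then NaOH (aq), H2O2, 0 °C
Reagents that add atoms: hydrogen peroxide, OO
Why: Anti-Markovnikov hydroboration–oxidation with 9-BBN takes a monosubstituted alkene much faster than an internal alkyne or the crowded 1,2-disubstituted C8=C9 alkene; C10 is untouched and its descriptor changes from R to S only because the vinyl group becomes a saturated chain.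

Step 10
Reactants: 16 (3S,4E,6R)-6-methyl-3-(propan-2-yl)-6-(triethylsilyloxy)undec-4-en-9-yn-1-ol
Product: 17 (3S,4E,6R)-6-methyl-3-(propan-2-yl)-6-(triethylsilyloxy)undec-4-en-9-yn-1-yl trifluoromethanesulfonate
Conditions: Tf2O, 2,6-lutidine, CH2Cl2, −78 °C; cold work-up, used at once
Reagents that add atoms: trifluoromethanesulfonic anhydride, O=S(=O)(OS(=O)(=O)C(F)(F)F)C(F)(F)F
Why: Triflation of the primary alcohol at low temperature with a hindered base gives the most reactive sp3 electrophile available for the enolate alkylation that follows.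

Step 11
Reactants: 18 ethyl (3R)-4-chloro-3-hydroxybutanoate
Product: 19 ethyl 2-[(2R)-oxiran-2-yl]acetate
Conditions: Ag2O, DME, 60 °C, dark
Reagents that add atoms: none
Why: Silver-assisted intramolecular Williamson closure of the chlorohydrin works without strong base, which avoids opening the β,γ-epoxy ester to the 4-hydroxycrotonate, and it leaves the C–O bond at the stereocentre intact.

Step 12
Reactants: 19 ethyl 2-[(2R)-oxiran-2-yl]acetate
Product: 20 ethyl (3S)-3-hydroxyhept-5-ynoate
Conditions: propyne, n-BuLi, THF, −78 °C; BF3·OEt2; then 19, −78 °C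
Reagents that add atoms: propyne, CC#C
Why: In this Yamaguchi-type alkynylation the weakly basic alkynyl–BF3 species opens the activated epoxide at its CH2 terminus at −78 °C, where the ester and its acidic α-CH2 should survive; the carbinol centre is not touched and its descriptor changes from R to S only through the priority switch.

Step 13
Reactants: 20 ethyl (3S)-3-hydroxyhept-5-ynoate
Product: 22 ethyl (2S,3S)-3-hydroxy-2-methylhept-5-ynoate, via dilithium dianion 21 (not isolated)
Conditions: LiN(iPr)2 (2.2 equiv), THF, −78 → −20 °C; then MeI, DMPU, −78 → 0 °C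
Reagents that add atoms: iodomethane, CI
Why: In the Frater–Seebach alkylation the chelated alkoxide–enolate is methylated on the face away from the carbinol side chain, giving the anti product; the new α-centre is erased again in step 14.

Step 14
Reactants: 22 ethyl (2S,3S)-3-hydroxy-2-methylhept-5-ynoate; 17 (3S,4E,6R)-6-methyl-3-(propan-2-yl)-6-(triethylsilyloxy)undec-4-en-9-yn-1-yl trifluoromethanesulfonate
Product: 24 ethyl (2S,3S)-3-hydroxy-2-methyl-2-[(3S,4E,6R)-6-methyl-3-(propan-2-yl)-6-(triethylsilyloxy)undec-4-en-9-yn-1-yl]hept-5-ynoate, via dilithium dianion 23 (not isolated)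
Conditions: 22 (1.5 equiv), LiN(iPr)2 (2.2 equiv per 22), THF, −78 → −20 °C; then 17, THF/DMPU, −78 → −30 °C
Reagents that add atoms: none
Why: A second Frater–Seebach alkylation lets the primary triflate attack the chelated tetrasubstituted enolate on the same face as before, so C12 ends anti and the methyl group syn to the C1 oxygen, which sets the quaternary C13 (S) from the C1 carbinol.

Step 15
Reactants: 24 ethyl (2S,3S)-3-hydroxy-2-methyl-2-[(3S,4E,6R)-6-methyl-3-(propan-2-yl)-6-(triethylsilyloxy)undec-4-en-9-yn-1-yl]hept-5-ynoate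
Product: 25 ethyl (1S,7R,8E,10S,13S)-1-hydroxy-7,13-dimethyl-10-(propan-2-yl)-7-(triethylsilyloxy)cyclotridec-8-en-3-yne-13-carboxylate (target numbering)
Conditions: Mo(≡CC6H4OMe-4)(OSiPh3)3 (15 mol%), 5 Å molecular sieves, toluene (2 mM), 80 °C
Reagents that add atoms: none
Why: Ring-closing alkyne metathesis of the two methyl-capped alkynes forms C3≡C4 in a 13-membered cycloalkyne, a ring size within the reach of this reaction; the sieves trap but-2-yne, and the alkenes and the hindered secondary hydroxyl should not engage the alkylidyne.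

Step 16
Reactants: 25 ethyl (1S,7R,8E,10S,13S)-1-hydroxy-7,13-dimethyl-10-(propan-2-yl)-7-(triethylsilyloxy)cyclotridec-8-en-3-yne-13-carboxylate
Product: 26 ethyl (1S,3Z,7R,8E,10S,13S)-1-hydroxy-7,13-dimethyl-10-(propan-2-yl)-3-(tributylstannyl)-7-(triethylsilyloxy)cyclotrideca-3,8-diene-13-carboxylate (target numbering)
Conditions: Bu3SnH (1.2 equiv, slow addition), [Cp*RuCl]4 (5 mol%), CH2Cl2, rt
Reagents that add atoms: tributyltin hydride, CCCC[SnH](CCCC)CCCC
Why: In the ruthenium-catalysed trans-hydrostannation the free homopropargylic C1 hydroxyl hydrogen-bonds to the Ru–Cl unit and steers tin to the proximal C3, while H adds to C4 from the opposite side, which places ring carbons C2 and C5 trans.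

Step 17
Reactants: 26 ethyl (1S,3Z,7R,8E,10S,13S)-1-hydroxy-7,13-dimethyl-10-(propan-2-yl)-3-(tributylstannyl)-7-(triethylsilyloxy)cyclotrideca-3,8-diene-13-carboxylate
Product: 27 ethyl (1S,3E,7R,8E,10S,13S)-1-hydroxy-3,7,13-trimethyl-10-(propan-2-yl)-7-(triethylsilyloxy)cyclotrideca-3,8-diene-13-carboxylate (target numbering)
Conditions: MeI, Cu(O2CC4H3S) (copper thiophene-2-carboxylate), [NBu4][Ph2PO2], Pd(PPh3)4 (cat.), DMF, rt
Reagents that add atoms: iodomethane, CI
Why: This copper-assisted Stille-type methylation replaces tin by methyl with retention of alkene geometry, giving E-C3(Me)=C4, and the phosphinate salt scavenges the tin residue.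

Step 18
Reactants: 27 ethyl (1S,3E,7R,8E,10S,13S)-1-hydroxy-3,7,13-trimethyl-10-(propan-2-yl)-7-(triethylsilyloxy)cyclotrideca-3,8-diene-13-carboxylate
Product: 28 (1S,3E,7R,8E,10S,13R)-13-(hydroxymethyl)-3,7,13-trimethyl-10-(propan-2-yl)-7-(triethylsilyloxy)cyclotrideca-3,8-dien-1-ol (target numbering)
Conditions: LiAlH4, THF, 0 °C
Reagents that add atoms: none
Why: Hydride reduction of the neopentyl ester gives the primary alcohol without affecting the isolated alkenes or the silyl ether; the C13 descriptor changes to R only through the priority switch.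

Step 19
Reactants: 28 (1S,3E,7R,8E,10S,13R)-13-(hydroxymethyl)-3,7,13-trimethyl-10-(propan-2-yl)-7-(triethylsilyloxy)cyclotrideca-3,8-dien-1-ol
Product: 29 (1S,3E,7R,8E,10S,13S)-1-hydroxy-3,7,13-trimethyl-10-(propan-2-yl)-7-(triethylsilyloxy)cyclotrideca-3,8-diene-13-carbaldehyde (target numbering)
Conditions: TEMPO (cat.), PhI(OAc)2, CH2Cl2, rt
Reagents that add atoms: none
Why: The oxoammonium oxidation (TEMPO with PhI(OAc)2) takes the primary alcohol in preference to the hindered secondary C1 hydroxyl, and the aldehyde cannot enolise or eliminate because C13 is quaternary.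

Step 20
Reactants: 29 (1S,3E,7R,8E,10S,13S)-1-hydroxy-3,7,13-trimethyl-10-(propan-2-yl)-7-(triethylsilyloxy)cyclotrideca-3,8-diene-13-carbaldehyde
Product: 30 (1S,3E,7R,8E,10S,13S)-13-formyl-3,7,13-trimethyl-10-(propan-2-yl)-7-(triethylsilyloxy)cyclotrideca-3,8-dien-1-yl acetate (target numbering)
Conditions: Ac2O, pyridine, DMAP (cat.), CH2Cl2, 0 °C → rt
Reagents that add atoms: acetic anhydride, CC(=O)OC(C)=O
Why: DMAP-catalysed acetylation esterifies the only free hydroxyl under weakly basic conditions that should not trigger retro-aldol cleavage.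

Step 21
Reactants: 30 (1S,3E,7R,8E,10S,13S)-13-formyl-3,7,13-trimethyl-10-(propan-2-yl)-7-(triethylsilyloxy)cyclotrideca-3,8-dien-1-yl acetate
Product: 31 (1S,3E,7R,8E,10S,13S)-13-formyl-7-hydroxy-3,7,13-trimethyl-10-(propan-2-yl)cyclotrideca-3,8-dien-1-yl acetate
Conditions: HF·pyridine, pyridine, THF, 0 °C → rt
Reagents that add atoms: none
Why: Buffered fluoride desilylation frees the tertiary allylic C7 alcohol without ionising it and without cleaving the acetate or disturbing the non-enolisable aldehyde.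

**Compound list**

1 | (R)-linalool, (3R)-3,7-dimethylocta-1,6-dien-3-ol | CC(C)=CCC[C@@](C)(O)C=C | starting material
2 | triethyl{[(3R)-3,7-dimethylocta-1,6-dien-3-yl]oxy}silane | CC(C)=CCC[C@@](C)(O[Si](CC)(CC)CC)C=C | intermediate
3 | 3,3-dimethyl-5-[(3R)-3-methyl-3-(triethylsilyloxy)pent-4-en-1-yl]-1,2,4-trioxolane (ozonide) | CC1(C)OOC(CC[C@@](C)(O[Si](CC)(CC)CC)C=C)O1 | intermediate
4 | (4R)-4-methyl-4-(triethylsilyloxy)hex-5-enal | O=CCC[C@@](C)(O[Si](CC)(CC)CC)C=C | intermediate
5 | triethyl{[(3R)-3-methylhept-1-en-6-yn-3-yl]oxy}silane | C#CCC[C@@](C)(O[Si](CC)(CC)CC)C=C | intermediate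
6 | lithium acetylide of 5 | [Li]C#CCC[C@@](C)(O[Si](CC)(CC)CC)C=C | intermediate
7 | triethyl{[(3R)-3-methyloct-1-en-6-yn-3-yl]oxy}silane | CC#CCC[C@@](C)(O[Si](CC)(CC)CC)C=C | intermediate
8 | 3-[(2R)-2-(triethylsilyloxy)hept-5-yn-2-yl]-1,2,4-trioxolane (ozonide) | CC#CCC[C@@](C)(O[Si](CC)(CC)CC)C1OCOO1 | intermediate
9 | (2R)-2-methyl-2-(triethylsilyloxy)hept-5-ynal | CC#CCC[C@@](C)(O[Si](CC)(CC)CC)C=O | intermediate
10 | 2-(dichloromethyl)-4,4,5,5-tetramethyl-1,3,2-dioxaborolane | ClC(Cl)B1OC(C)(C)C(C)(C)O1 | starting material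
11 | 4,4,5,5-tetramethyl-2-[(1E,3R)-3-methyl-3-(triethylsilyloxy)oct-1-en-6-yn-1-yl]-1,3,2-dioxaborolane | CC#CCC[C@@](C)(O[Si](CC)(CC)CC)/C=C/B1OC(C)(C)C(C)(C)O1 | intermediate
12 | (E)-4-methylpent-2-en-1-ol | CC(C)/C=C/CO | starting material
13 | diethyl (E)-4-methylpent-2-en-1-yl phosphate | CC(C)/C=C/COP(=O)(OCC)OCC | intermediate
14 | triethyl{[(3R,4E,6R)-6-methyl-3-(propan-2-yl)undeca-1,4-dien-9-yn-6-yl]oxy}silane | CC#CCC[C@@](C)(O[Si](CC)(CC)CC)/C=C/[C@H](C(C)C)C=C | intermediate
15 | 9-[(3S,4E,6R)-6-methyl-3-(propan-2-yl)-6-(triethylsilyloxy)undec-4-en-9-yn-1-yl]-9-borabicyclo[3.3.1]nonane | CC#CCC[C@@](C)(O[Si](CC)(CC)CC)/C=C/[C@H](C(C)C)CCB1C2CCCC1CCC2 | intermediate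
16 | (3S,4E,6R)-6-methyl-3-(propan-2-yl)-6-(triethylsilyloxy)undec-4-en-9-yn-1-ol | CC#CCC[C@@](C)(O[Si](CC)(CC)CC)/C=C/[C@H](C(C)C)CCO | intermediate
17 | (3S,4E,6R)-6-methyl-3-(propan-2-yl)-6-(triethylsilyloxy)undec-4-en-9-yn-1-yl trifluoromethanesulfonate | CC#CCC[C@@](C)(O[Si](CC)(CC)CC)/C=C/[C@H](C(C)C)CCOS(=O)(=O)C(F)(F)F | intermediate
18 | ethyl (3R)-4-chloro-3-hydroxybutanoate | CCOC(=O)C[C@@H](O)CCl | starting material
19 | ethyl 2-[(2R)-oxiran-2-yl]acetate | CCOC(=O)C[C@@H]1CO1 | intermediate
20 | ethyl (3S)-3-hydroxyhept-5-ynoate | CCOC(=O)C[C@@H](O)CC#CC | intermediate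
21 | dilithium alkoxide–enolate of 20 | [Li+].[Li+].CCOC([O-])=C[C@@H]([O-])CC#CC | intermediate
22 | ethyl (2S,3S)-3-hydroxy-2-methylhept-5-ynoate | CCOC(=O)[C@@H](C)[C@@H](O)CC#CC | intermediate
23 | dilithium alkoxide–enolate of 22 | [Li+].[Li+].CCOC([O-])=C(C)[C@@H]([O-])CC#CC | intermediate
24 | ethyl (2S,3S)-3-hydroxy-2-methyl-2-[(3S,4E,6R)-6-methyl-3-(propan-2-yl)-6-(triethylsilyloxy)undec-4-en-9-yn-1-yl]hept-5-ynoate | CC#CCC[C@@](C)(O[Si](CC)(CC)CC)/C=C/[C@H](C(C)C)CC[C@](C)(C(=O)OCC)[C@@H](O)CC#CC | intermediate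
25 | ethyl (1S,7R,8E,10S,13S)-1-hydroxy-7,13-dimethyl-10-(propan-2-yl)-7-(triethylsilyloxy)cyclotridec-8-en-3-yne-13-carboxylate (target numbering) | O[C@H]1CC#CCC[C@@](C)(O[Si](CC)(CC)CC)/C=C/[C@H](C(C)C)CC[C@]1(C)C(=O)OCC | intermediate
26 | ethyl (1S,3Z,7R,8E,10S,13S)-1-hydroxy-7,13-dimethyl-10-(propan-2-yl)-3-(tributylstannyl)-7-(triethylsilyloxy)cyclotrideca-3,8-diene-13-carboxylate (target numbering) | O[C@H]1C/C([Sn](CCCC)(CCCC)CCCC)=C/CC[C@@](C)(O[Si](CC)(CC)CC)/C=C/[C@H](C(C)C)CC[C@]1(C)C(=O)OCC | intermediate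
27 | ethyl (1S,3E,7R,8E,10S,13S)-1-hydroxy-3,7,13-trimethyl-10-(propan-2-yl)-7-(triethylsilyloxy)cyclotrideca-3,8-diene-13-carboxylate (target numbering) | O[C@H]1C/C(C)=C/CC[C@@](C)(O[Si](CC)(CC)CC)/C=C/[C@H](C(C)C)CC[C@]1(C)C(=O)OCC | intermediate
28 | (1S,3E,7R,8E,10S,13R)-13-(hydroxymethyl)-3,7,13-trimethyl-10-(propan-2-yl)-7-(triethylsilyloxy)cyclotrideca-3,8-dien-1-ol (target numbering) | O[C@H]1C/C(C)=C/CC[C@@](C)(O[Si](CC)(CC)CC)/C=C/[C@H](C(C)C)CC[C@]1(C)CO | intermediate
29 | (1S,3E,7R,8E,10S,13S)-1-hydroxy-3,7,13-trimethyl-10-(propan-2-yl)-7-(triethylsilyloxy)cyclotrideca-3,8-diene-13-carbaldehyde (target numbering) | O[C@H]1C/C(C)=C/CC[C@@](C)(O[Si](CC)(CC)CC)/C=C/[C@H](C(C)C)CC[C@]1(C)C=O | intermediate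
30 | (1S,3E,7R,8E,10S,13S)-13-formyl-3,7,13-trimethyl-10-(propan-2-yl)-7-(triethylsilyloxy)cyclotrideca-3,8-dien-1-yl acetate (target numbering) | CC(=O)O[C@H]1C/C(C)=C/CC[C@@](C)(O[Si](CC)(CC)CC)/C=C/[C@H](C(C)C)CC[C@]1(C)C=O | intermediate
31 | (1S,3E,7R,8E,10S,13S)-13-formyl-7-hydroxy-3,7,13-trimethyl-10-(propan-2-yl)cyclotrideca-3,8-dien-1-yl acetate | CC(=O)O[C@H]1C/C(C)=C/CC[C@@](C)(O)/C=C/[C@H](C(C)C)CC[C@]1(C)C=O | target

**Step count and risks**

Total step count: 21. Longest linear sequence: 17 steps (steps 1–6, 8–10, 14–21).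

The three steps most likely to fail:

Step 8. What may go wrong: boron-to-copper transfer of the hindered alkenyl group may be slow and lose out to protodeboronation, SN2 substitution to the linear diene may compete, or the catalyst may give poor facial selectivity at C10. Fallback, setting out from aldehyde 9 and coming back at alcohol 16: CrCl2/CHI3 iodo-olefination of 9 gives triethyl{[(1E,3R)-1-iodo-3-methyloct-1-en-6-yn-3-yl]oxy}silane F1. Iodine–lithium exchange (t-BuLi, Et2O, −78 °C) and transfer to magnesium and copper (MgBr2·OEt2, CuBr·SMe2) give an alkenylcopper reagent. This is added in conjugate fashion to (4S)-3-[(2E)-4-methylpent-2-enoyl]-4-phenyl-1,3-oxazolidin-2-one F2, made from (E)-4-methylpent-2-enoic acid and (S)-4-phenyloxazolidin-2-one through the pivaloyl mixed anhydride. Attack on the chelated s-cis enoyl imide from the face away from the phenyl group should give (4S)-3-[(3S,4E,6R)-6-methyl-3-(propan-2-yl)-6-(triethylsilyloxy)undec-4-en-9-ynoyl]-4-phenyl-1,3-oxazolidin-2-one F3, with C10 set by the auxiliary and the same C9–C10 bond formed. LiBH4 then removes the auxiliary and delivers 16 directly, so steps 6 to 9 are bypassed.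

Step 14. What may go wrong: the tetrasubstituted dianion may be too hindered to displace the triflate at carbon, leaving O-alkylation of the alkoxide or elimination of the triflate as the main pathways. Fallback, setting out from triflate 17 and coming back at 24: the hindered bond is made with iodomethane instead, and C1 is reset by a catalyst.
- Commercial ethyl (3S)-4-chloro-3-hydroxybutanoate is taken through the conditions of steps 11 and 12 to ethyl 2-[(2S)-oxiran-2-yl]acetate F4 and ethyl (3R)-3-hydroxyhept-5-ynoate F5.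
- The unhindered dianion of F5 is alkylated with 17 (Frater–Seebach, anti) to give ethyl (2R,3R)-3-hydroxy-2-[(3S,4E,6R)-6-methyl-3-(propan-2-yl)-6-(triethylsilyloxy)undec-4-en-9-yn-1-yl]hept-5-ynoate F6.
- A second Frater–Seebach alkylation with iodomethane builds the quaternary centre with the required C13 configuration, giving ethyl (2S,3R)-3-hydroxy-2-methyl-2-[(3S,4E,6R)-6-methyl-3-(propan-2-yl)-6-(triethylsilyloxy)undec-4-en-9-yn-1-yl]hept-5-ynoate F7, the C1 epimer of 24.
- Dess–Martin oxidation gives the non-epimerisable ethyl (2S)-2-methyl-2-[(3S,4E,6R)-6-methyl-3-(propan-2-yl)-6-(triethylsilyloxy)undec-4-en-9-yn-1-yl]-3-oxohept-5-ynoate F8.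
- Corey–Bakshi–Shibata reduction with the (R)-methyl oxazaborolidine and catecholborane at low temperature, with the quaternary carbon as the large group, should return 24.

Step 16. What may go wrong: tin may be delivered to C4 as well as C3, because the directing hydroxyl is only homopropargylic and can hydrogen-bond to the neighbouring ester instead of the Ru–Cl unit. Fallback, setting out from cycloalkyne 25 and coming back at 27: the hydroxyl is tied to the silicon reagent so that regiochemistry is fixed by ring size.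
- Silylation of 25 with 1,1,3,3-tetramethyldisilazane gives the dimethylsilyl ether F9.
- [RuCl2(C6H6)]2 in CH2Cl2 brings about intramolecular anti-hydrosilylation in the exo mode, giving the five-membered cyclic dimethylsiloxane F10 with silicon on C3 and hydrogen on C4 trans to it.
- Iododesilylation with N-iodosuccinimide in buffered hexafluoroisopropanol, with retention, gives the (Z)-alkenyl iodide F11.
- Negishi methylation (MeZnCl, Pd(PPh3)4, THF) gives 27, so stannane 26 and step 17 are bypassed.

**Further compounds**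

F1 | step 8 | triethyl{[(1E,3R)-1-iodo-3-methyloct-1-en-6-yn-3-yl]oxy}silane | CC#CCC[C@@](C)(O[Si](CC)(CC)CC)/C=C/I
F2 | step 8 | (4S)-3-[(2E)-4-methylpent-2-enoyl]-4-phenyl-1,3-oxazolidin-2-one | CC(C)/C=C/C(=O)N1[C@@H](c2ccccc2)COC1=O
F3 | step 8 | (4S)-3-[(3S,4E,6R)-6-methyl-3-(propan-2-yl)-6-(triethylsilyloxy)undec-4-en-9-ynoyl]-4-phenyl-1,3-oxazolidin-2-one | CC#CCC[C@@](C)(O[Si](CC)(CC)CC)/C=C/[C@H](C(C)C)CC(=O)N1[C@@H](c2ccccc2)COC1=O
F4 | step 14 | ethyl 2-[(2S)-oxiran-2-yl]acetate | CCOC(=O)C[C@H]1CO1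
F5 | step 14 | ethyl (3R)-3-hydroxyhept-5-ynoate | CCOC(=O)C[C@H](O)CC#CC
F6 | step 14 | ethyl (2R,3R)-3-hydroxy-2-[(3S,4E,6R)-6-methyl-3-(propan-2-yl)-6-(triethylsilyloxy)undec-4-en-9-yn-1-yl]hept-5-ynoate | CC#CCC[C@@](C)(O[Si](CC)(CC)CC)/C=C/[C@H](C(C)C)CC[C@@H](C(=O)OCC)[C@H](O)CC#CC
F7 | step 14 | ethyl (2S,3R)-3-hydroxy-2-methyl-2-[(3S,4E,6R)-6-methyl-3-(propan-2-yl)-6-(triethylsilyloxy)undec-4-en-9-yn-1-yl]hept-5-ynoate | CC#CCC[C@@](C)(O[Si](CC)(CC)CC)/C=C/[C@H](C(C)C)CC[C@](C)(C(=O)OCC)[C@H](O)CC#CC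
F8 | step 14 | ethyl (2S)-2-methyl-2-[(3S,4E,6R)-6-methyl-3-(propan-2-yl)-6-(triethylsilyloxy)undec-4-en-9-yn-1-yl]-3-oxohept-5-ynoate | CC#CCC[C@@](C)(O[Si](CC)(CC)CC)/C=C/[C@H](C(C)C)CC[C@](C)(C(=O)OCC)C(=O)CC#CC
F9 | step 16 | O-dimethylsilyl ether of 25: ethyl (1S,7R,8E,10S,13S)-1-(dimethylsilyloxy)-7,13-dimethyl-10-(propan-2-yl)-7-(triethylsilyloxy)cyclotridec-8-en-3-yne-13-carboxylate (target numbering) | C[SiH](C)O[C@H]1CC#CCC[C@@](C)(O[Si](CC)(CC)CC)/C=C/[C@H](C(C)C)CC[C@]1(C)C(=O)OCC
F10 | step 16 | cyclic dimethylsiloxane in which SiMe2 bridges the C1 oxygen and C3 of the 13-membered ring (2,2-dimethyl-1,2-oxasilolane), (3Z)-C3=C4 with silicon cis to C5, other centres as in 25 | C[Si]2(C)O[C@H]1C/C2=C/CC[C@@](C)(O[Si](CC)(CC)CC)/C=C/[C@H](C(C)C)CC[C@]1(C)C(=O)OCC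
F11 | step 16 | ethyl (1S,3Z,7R,8E,10S,13S)-1-hydroxy-3-iodo-7,13-dimethyl-10-(propan-2-yl)-7-(triethylsilyloxy)cyclotrideca-3,8-diene-13-carboxylate (target numbering) | O[C@H]1C/C(I)=C/CC[C@@](C)(O[Si](CC)(CC)CC)/C=C/[C@H](C(C)C)CC[C@]1(C)C(=O)OCC
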